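The numbers of this flask are assumed, and the outcome is calculated.

Two clocks run in this flask.

    reagent in the reaction phase ⇌ reagent in the second phase, rate k1*([reagent in the reaction phase] - [reagent in the second phase]/K1) per volume of the first phase (K1 = 0.53, k1 = 0.0317 s⁻¹)
    substrate + reagent in the reaction phase → target (k2 = 2.03 M⁻¹ s⁻¹)
    target ⇌ product in the second phase, rate k3*([target] - [product in the second phase]/K3) per volume of the first phase (K3 = 3.0, k3 = 0.0366 s⁻¹)
    target → decomposed product (k4 = 0.0148 s⁻¹)
    reagent in the reaction phase + protic impurity → quenched reagent (k5 = 0.309 M⁻¹ s⁻¹)
    substrate ⇌ dormant form (K6 = 0.98, k6 = 0.0388 s⁻¹)

substrate 0.22 M; reagent in the second phase 0.209 M; protic impurity 0.110 M; time 1.0 min; volume of the second phase over the first 1.0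

- amount of target and product in the second phase together at 1.0 min, in percent of the substrate charged
- the change that raises the amount of target and product in the second phase together at 1.0 min, in percent of the substrate charged most ("none" if none brings more than 2 percentage points) (violet / blue / grey / none)
- amount of target and product in the second phase together at 1.0 min, in percent of the substrate charged, after violet

The first clock is the feed. While backflow is small, reagent in the second phase drains with half-time 0.193 min. Backflow is small early on because reagent in the reaction phase lasts 1.6 s against substrate as charged, shorter than that half-time. No charge enters that formula.

The second clock is the decay of target and product in the second phase together. Step 4 acts in the first phase, so their loss rate is its constant times the first-phase share. The first answer takes that share from the partition ratio. But loss keeps draining the first phase, which lowers the ratio of target in the first phase to product in the second phase to one over the partition ratio, minus the loss rate over the transfer coefficient of step 3. Each answer therefore goes back in: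

| Round | First-phase share | Half-life |
|---|---|---|
| first | 0.250 | 3.12 min |
| second | 0.188 | 4.14 min |
| third | 0.205 | 3.82 min |

The last figure is the holding half-life, and it is 19.8 times the feed half-time. Target therefore builds first and decays later, with a crest near 0.876 min, close to the asked time. This reckoning gives times, not the yield. The choice among the changes rests on amount: reagent is the limiting reagent, its charge of 0.209 M being less than the 0.22 M of substrate, and the feed half-time is shorter than the run, so this reckoning favours blue, which adds reagent.

The forecast gives 51 %, blue as best, and 52.5 % after violet, on the ground that “reagent supply limits the rate”.

The flask gives 50.8 %, 52.9 % after violet, and blue as best, with a gain of 15 percentage points. Its 50.8 % at the asked time stands above the 46.3 % read at 0.500 min and the 45.8 % read at 2.00 min, so the reckoned crest lies between readings that bracket it. With a holding half-life of 3.82 min, the 42.2 % read in the same flask at 2.5 min should fall to 32.1 % by 4.0 min, and the flask read then holds 32.4 %.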